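**Retrosynthetic overview**
- The cyclohexenone is disconnected to an isomeric 2-acetonyl-2,3-dihydro-4H-pyran-4-one: a polyketide-type aldol of the methyl ketone onto the pyranone carbonyl, then β-elimination of the ring oxygen (aldol, then "dehydration").
- The ring-oxygen stereocentre of the pyranone dictates the tertiary carbinol and is destroyed in the same operation (traceless 1,3-relay).
- The pyranone comes from a β-hydroxy ketone and oleoyl chloride (C-acylation, then acid cyclodehydration).
- The β-hydroxy ketone comes from acetone and a ketal-protected 3-oxobutanal by catalytic asymmetric aldol; the aldehyde comes from the ethylene ketal of ethyl acetoacetate.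
- Ring order: dihydropyranone first, then a transient 2-oxabicyclo[3.3.1]nonene, which opens to the cyclohexenone.

Assumption: the D-prolinamide catalyst shows the usual proline-type facial selectivity with the ketal aldehyde (L-series gives the (R)-type aldol, D-series its mirror image); if the sense is reversed, the L-catalyst is used and nothing else changes.

**Step 1**
Reactants: 1 ethyl 2-(2-methyl-1,3-dioxolan-2-yl)acetate
Product: 2 2-(2-methyl-1,3-dioxolan-2-yl)acetaldehyde
Conditions: DIBAL-H (1.05 equiv), CH2Cl2, −78 °C; MeOH, then aq. Rochelle salt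
Reagents that add atoms: none
Why: DIBAL-H partial reduction of an ester stops at the aluminium hemiacetal at −78 °C and releases the aldehyde on work-up, and the ketal is inert to hydride.

**Step 2**
Reactants: 2 2-(2-methyl-1,3-dioxolan-2-yl)acetaldehyde; 3 acetone
Product: 4 (S)-4-hydroxy-5-(2-methyl-1,3-dioxolan-2-yl)pentan-2-one
Conditions: acetone (solvent, large excess), (R)-N-[(R)-1-hydroxy-4-methyl-1,1-diphenylpentan-2-yl]pyrrolidine-2-carboxamide (10 mol%), −35 °C, 48 h
Reagents that add atoms: none
Why: Enamine-catalysed direct asymmetric aldol addition of acetone (proline-type, prolinamide variant for α-unbranched aldehydes), in which the D-configured catalyst delivers the acetone enamine to one aldehyde face through amide N–H/O–H hydrogen bonding and sets the carbinol as (S), while excess acetone at low temperature suppresses self-aldol and β-elimination of 2.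

**Step 3**
Reactants: 4 (S)-4-hydroxy-5-(2-methyl-1,3-dioxolan-2-yl)pentan-2-one; 5 (Z)-octadec-9-enoyl chloride (oleoyl chloride)
Product: 7 (R)-6-[(Z)-heptadec-8-en-1-yl]-2-(2-oxopropyl)-2,3-dihydro-4H-pyran-4-one, via hydroxy diketone ketal 6 (not isolated)
Conditions: LiHMDS (2.2 equiv), THF, −78 °C; 5 (1.0 equiv), −78 → −20 °C; then 3 M HCl (aq), THF, 0 °C → rt, 2 h
Reagents that add atoms: water, O
Why: The alkoxide/kinetic methyl-enolate dianion of 4 is acylated at carbon by 5 (Claisen-type acylation, any O-acylated material converging by a Baker–Venkataraman-type O→C acyl shift through a six-membered transition state) to the β-diketonate 6, and aqueous acid then closes the free OH onto the distal carbonyl with dehydration to the vinylogous ester (cyclodehydration of a δ-hydroxy-β-diketone) and hydrolyses the dioxolane, the carbinol C–O bond being untouched so that (S)-4 becomes (R)-7 only through a change of CIP priorities.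

**Step 4**
Reactants: 7 (R)-6-[(Z)-heptadec-8-en-1-yl]-2-(2-oxopropyl)-2,3-dihydro-4H-pyran-4-one
Product: 9 (R)-5-hydroxy-5-[(Z)-2-oxononadec-10-en-1-yl]cyclohex-2-en-1-one, via bridged ketol 8 (not isolated)
Conditions: 7 added to LiHMDS (1.05 equiv), THF, −78 °C, 1 h; AcOH (1.2 equiv), −78 °C; then DBU (0.5 equiv), −78 → 0 °C, 30 min; pH 7 buffer
Reagents that add atoms: none
Why: Proposed new method: the kinetic lithium enolate of the methyl ketone adds 1,2 to the pyranone carbonyl (intramolecular aldol as in 3-acetonylcyclohexanone → 1-hydroxybicyclo[3.3.1]nonan-3-one, combined with Stork–Danheiser-type 1,2-addition of a hard enolate to a vinylogous ester), which the three-atom tether allows only on the face bearing the acetonyl arm so that the ring-oxygen stereocentre fixes the new carbinol as (R); in ketol 8 the ring C–O bond is anti-periplanar to an axial α-hydrogen of the new ketone, so DBU triggers an E1cB retro-oxa-Michael opening (closest known type: base-induced β-alkoxy ketone elimination) that expels the oxygen as an enolate, which tautomerises irreversibly to the side-chain ketone and erases the relay stereocentre while forming the enone.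

**Compound list**
1 | ethyl 2-(2-methyl-1,3-dioxolan-2-yl)acetate | CCOC(=O)CC1(C)OCCO1 | starting material
2 | 2-(2-methyl-1,3-dioxolan-2-yl)acetaldehyde | O=CCC1(C)OCCO1 | intermediate
3 | acetone | CC(C)=O | starting material
4 | (S)-4-hydroxy-5-(2-methyl-1,3-dioxolan-2-yl)pentan-2-one | CC(=O)C[C@H](O)CC1(C)OCCO1 | intermediate
5 | (Z)-octadec-9-enoyl chloride | CCCCCCCC/C=C\CCCCCCCC(Cl)=O | starting material
6 | (2S,14Z)-2-hydroxy-1-(2-methyl-1,3-dioxolan-2-yl)tricos-14-ene-4,6-dione | CC1(OCCO1)C[C@@H](O)CC(=O)CC(=O)CCCCCCC/C=C\CCCCCCCC | intermediate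
7 | (R)-6-[(Z)-heptadec-8-en-1-yl]-2-(2-oxopropyl)-2,3-dihydro-4H-pyran-4-one | CC(=O)C[C@@H]1CC(=O)C=C(CCCCCCC/C=C\CCCCCCCC)O1 | intermediate
8 | (1S,5S)-3-[(Z)-heptadec-8-en-1-yl]-5-hydroxy-2-oxabicyclo[3.3.1]non-3-en-7-one | O[C@]12CC(=O)C[C@H](C1)OC(CCCCCCC/C=C\CCCCCCCC)=C2 | intermediate
9 | (R)-5-hydroxy-5-[(Z)-2-oxononadec-10-en-1-yl]cyclohex-2-en-1-one | CCCCCCCC/C=C\CCCCCCCC(=O)C[C@]1(O)CC=CC(=O)C1 | target

**Totals**
Total step count: 4. Longest linear sequence: 4 (1 → 2 → 4 → 7 → 9).

**Steps most likely to fail, with fallbacks**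

Step 4 (highest risk). Possible failures:
- enolisation at the acetonyl CH2 or the pyranone α-CH2, which opens the pyranone to an achiral dienone;
- 1,4- instead of 1,2-addition, giving a 9-oxabicyclo[3.3.1]nonanedione;
- retro-aldol of 8 before it fragments;
- base-induced loss of the tertiary OH from 9, giving the phenol (hence cold, short exposure to DBU).

Fallback, setting out from 7 and coming back at 8: the kinetic enolate is trapped in situ (LiHMDS, TMSCl, THF, −78 °C) as (R)-6-[(Z)-heptadec-8-en-1-yl]-2-{2-[(trimethylsilyl)oxy]prop-2-en-1-yl}-2,3-dihydro-4H-pyran-4-one F1. Without isolation this is brominated with NBS (THF, −78 → 0 °C) to (S)-2-(3-bromo-2-oxopropyl)-6-[(Z)-heptadec-8-en-1-yl]-2,3-dihydro-4H-pyran-4-one F2, which is purified so that regiochemistry is secured before ring closure. SmI2 (2.2 equiv, THF, −78 °C) then generates the samarium(III) enolate regiospecifically under non-basic conditions (Reformatsky-type aldol); the oxophilic metal favours carbonyl addition and a non-reverting aldolate. Buffered work-up gives 8, which is fragmented with DBU as in step 4.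

Step 3. Possible failures: O- or double acylation, enolate equilibration with β-elimination of the acyloxy group, or side reactions of the liberated methyl ketone in the acid stage.

Fallback, setting out from 4 and coming back at 7: the C–C bond is made by aldol and oxidation instead of acylation. TBSCl/imidazole (DMF) gives (S)-4-[(tert-butyldimethylsilyl)oxy]-5-(2-methyl-1,3-dioxolan-2-yl)pentan-2-one F3. Its kinetic methyl enolate (LDA, THF, −78 °C) adds to (Z)-octadec-9-enal (CCCCCCCC/C=C\CCCCCCCC=O) to give (2S,14Z)-2-[(tert-butyldimethylsilyl)oxy]-6-hydroxy-1-(2-methyl-1,3-dioxolan-2-yl)tricos-14-en-4-one F4 as a mixture of C6 epimers. Dess–Martin periodinane/NaHCO3 oxidises this to (2S,14Z)-2-[(tert-butyldimethylsilyl)oxy]-1-(2-methyl-1,3-dioxolan-2-yl)tricos-14-ene-4,6-dione F5. 3 M HCl/THF (rt) then removes the silyl group, cyclodehydrates and cleaves the ketal to give 7.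

Step 2. Possible failures: aldehyde 2 may self-condense or lose the ketal oxygen by β-elimination under amine catalysis, or the ee may be insufficient for a single enantiomer.

Fallback, setting out from 2 and coming back at 4: reagent-controlled methallylboration with (−)-B-methallyldiisopinocampheylborane (Et2O, −78 °C; NaOH/H2O2 work-up; antipode chosen to give the (S)-alcohol) gives (S)-4-methyl-1-(2-methyl-1,3-dioxolan-2-yl)pent-4-en-2-ol F6. Ozonolysis (O3, CH2Cl2/MeOH, −78 °C; Me2S) converts it to 4; no other alkene is present at this stage.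

**Further compounds**
F1 | step 4 | (R)-6-[(Z)-heptadec-8-en-1-yl]-2-{2-[(trimethylsilyl)oxy]prop-2-en-1-yl}-2,3-dihydro-4H-pyran-4-one | C=C(O[Si](C)(C)C)C[C@@H]1CC(=O)C=C(CCCCCCC/C=C\CCCCCCCC)O1
F2 | step 4 | (S)-2-(3-bromo-2-oxopropyl)-6-[(Z)-heptadec-8-en-1-yl]-2,3-dihydro-4H-pyran-4-one | BrCC(=O)C[C@@H]1CC(=O)C=C(CCCCCCC/C=C\CCCCCCCC)O1
F3 | step 3 | (S)-4-[(tert-butyldimethylsilyl)oxy]-5-(2-methyl-1,3-dioxolan-2-yl)pentan-2-one | CC(=O)C[C@H](O[Si](C)(C)C(C)(C)C)CC1(C)OCCO1
F4 | step 3 | (2S,14Z)-2-[(tert-butyldimethylsilyl)oxy]-6-hydroxy-1-(2-methyl-1,3-dioxolan-2-yl)tricos-14-en-4-one (C6 epimers) | CC1(OCCO1)C[C@@H](O[Si](C)(C)C(C)(C)C)CC(=O)CC(O)CCCCCCC/C=C\CCCCCCCC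
F5 | step 3 | (2S,14Z)-2-[(tert-butyldimethylsilyl)oxy]-1-(2-methyl-1,3-dioxolan-2-yl)tricos-14-ene-4,6-dione | CC1(OCCO1)C[C@@H](O[Si](C)(C)C(C)(C)C)CC(=O)CC(=O)CCCCCCC/C=C\CCCCCCCC
F6 | step 2 | (S)-4-methyl-1-(2-methyl-1,3-dioxolan-2-yl)pent-4-en-2-ol | CC(=C)C[C@H](O)CC1(C)OCCO1
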